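**Remark (assumption).** (S)-4-(tert-Butyldimethylsilyloxy)cyclopent-2-en-1-one (1) is taken as a commercial, enantiopure building block. Compounds 6–8 are drawn as the cis,anti,cis photoadduct series, and C8 is left undefined in 6–11 because both epimers converge in step 9.

**Numbering.** Daucane numbering is used throughout. Ring A is C1 (quaternary, CH3), C2 (CH–OH), C3 (CH2), C4 (C(OH)-isopropyl), C5 (ring-fusion CH). Ring B is C5, C6 (CH–O-tiglate), C7 (CH2), C8 (C–CH3, epoxide), C9 (epoxide CH), C10 (CH–O-tiglate), C1. "Upper face" means the face that carries the C1 methyl group.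

## Analysis of the target

The target is a daucane sesquiterpenoid diester in which cyclopentane ring A and cycloheptane ring B share the C1–C5 bond. As encoded in the SMILES, the C1 methyl group and H-5 are on the same face, so the bicyclo[5.3.0]decane is cis-fused. There are eight stereocenters (1S,2S,4R,5S,6S,8S,9R,10R), and C8–C9–C10–C1–C5–C6 plus C4 form one unbroken stereochemical array. The upper face carries C1–CH3, H-5, the C2 hydroxyl, the C4 isopropyl group, the C6 tiglate and C8–CH3. The lower face carries the tertiary C4 hydroxyl, the C10 tiglate and the epoxide oxygen. Six of the ten ring carbons bear oxygen; the C4 hydroxyl is anti-1,3 to both the C2 and the C6 oxygen, and the epoxide is syn to the C10 oxygen. The quaternary C1 is flanked by two carbinol carbons (C2, C10), and the tertiary carbinol C4 sits next to the ring-fusion carbon C5. Sensitive groups are the trisubstituted epoxide (acid), the two E-enoate esters (base, nucleophiles, acyl migration) and, in intermediates, β-hydroxy carbonyl arrays (retro-aldol, dehydration). The three secondary oxygens must also be told apart, since C2 stays free while C6 and C10 are acylated. The feature used here is that the ester-bearing carbons C6 and C10 are 1,4-related across the ring-fusion bond C5–C1. Ring B is therefore a cyclopentane (C6–C7–C8–C9–C10) whose C6–C10 bond has been cut and whose two ends hang on C5 and C1, the retron of a cyclobutane-1,2-diol cleavage.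

## Retrosynthetic reasoning

16 ⇒ 15 (O–Si bond at C2). The free C2 hydroxyl is the only group that must stay masked to the end. It is carried as the silyl ether that is already present in building block 1 and never changes oxidation state.

15 ⇒ 14 ⇒ 13 (C10–O acyl bond; the two C–O bonds of the epoxide). The epoxide oxygen and the C10 oxygen are on the same face, which is the signature of a hydroxyl-directed epoxidation of allylic alcohol 13. The C10 ester is therefore made only after the directing hydroxyl has done its work.

13 ⇒ 12 ⇒ 11 (C10–H; C8=C9). The allylic alcohol comes from enone 12 by 1,2-reduction from the convex face, and the enone from ketone 11 by dehydrogenation. Because C1 is quaternary, the C10 ketone can enolize only toward C9, so the double bond can appear only at C8=C9 and the C8 stereocenter of 11 does not matter.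

11 ⇒ 10 ⇒ 9 (C6–O acyl bond; C6–H). The C6 oxygen is anti-1,3 to the tertiary C4 hydroxyl. Hydride delivered internally from that hydroxyl to diketone 9 sets C6 and also distinguishes the C6 from the C10 carbonyl, since only C6 is β to the hydroxyl. Acylating C6 at once avoids a protecting group.

9 ⇒ 8 ⇒ 7 (reconnection of C6–C10). The two carbonyls of 9 are 1,4-related across C5–C1 and are reconnected to the cis cyclobutane-1,2-diol 8. Ring B is thereby folded up as a cyclopentane fused to a four-membered ring. The C6–C10 bond is the bond that is not in the target; in the forward sense, glycol cleavage unveils the seven-membered ring with the cis fusion already in place.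

7 ⇒ 6 (C4–isopropyl bond). While ring B is still folded up, the C4 ketone of 6 sits in a rigid bicyclo[3.2.0]heptanone whose concave face is blocked. The isopropyl group is cut here because addition will come from the convex face (isopropyl cis to C1–CH3). No other carbonyl is present at this stage (C2 is an ether, C6 and C10 are silyl ethers), which avoids acidic 1,3-dicarbonyl arrays.

6 ⇒ 3 + 5 (C1–C10 and C5–C6). Cutting the cyclobutane across these two bonds gives enone 3 and the symmetrical enediol bis-silyl ether 5, the partners of a [2+2] photocycloaddition. One step makes the quaternary C1 and both ring-fusion stereocenters (cis by necessity), and attaches the five remaining carbons of ring B together with both ring-B carbinol oxygens. The only control element needed is the C2 silyloxy group of 3.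

3 ⇒ 2 ⇒ 1 and 5 ⇒ 4. Enone 3 is the β-methyl homologue of building block 1, made by conjugate methyl addition and re-oxidation of the trapped enol ether 2. Alkene 5 is the acyloin-type ring-closure product of diester 4.

## Alternatives that were turned down

Alternative 1: Disconnection of the C8=C9 double bond that precedes the epoxide, the textbook cut of a cycloheptene. The forward key step is ring-closing metathesis of diene A1 with the second-generation Grubbs catalyst. A1 is ring A carrying a 1-silyloxyallyl group on C1 and a 1-silyloxy-3-methylbut-3-enyl group on C5. It was turned down because the metathesis closes ring B but sets no stereocenter. The quaternary C1 and the carbinol centers C6 and C10 of A1 would have to be built one at a time by carbonyl additions next to a quaternary carbon, where 1,2-induction is hard to predict. Two extra protecting groups are needed, and the precursor costs far more steps than the one C=C bond the key step wins.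

Alternative 2: Disconnection of C1–C5 and C1–C10, with ring B seen as a benzene ring expanded by the carbene carbon C1 (intramolecular Buchner reaction). The forward key step is Rh2(OAc)4-catalysed decomposition of aryl diazo ketone A2 to the cycloheptatriene-fused cyclopentanone A3. The arene supplies C5–C10, its methoxy group the C6 oxygen and its methyl group C8–CH3. It was turned down on stereochemical grounds. In the cyclopropanation transition state the benzylic carbon C4 must place one substituent in the arene plane next to the methoxy-bearing ortho carbon. Allylic strain puts the small oxygen substituent there and the isopropyl group perpendicular, which leads to isopropyl trans to the C1 methyl as drawn in A3, the opposite of the target. In addition, 1,5 C–H insertion into the isopropyl methine competes, and C5 is sp2 in A3 so the cis fusion would rest on a protonation. Moving the isopropyl addition to a later C4 ketone would pair that ketone with the C2 ketone in an acidic 1,3-dione.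

Alternative 3: Disconnection of C1–C10 and C5–C6 by a (5+2) dipolar cycloaddition in which the C6 and C10 oxygens are one bridging ether oxygen. The forward key step is base-induced formation of the 3-oxidopyrylium ylide from acetoxypyranone A4 and its addition to enone 3, giving the 8-oxabicyclo[3.2.1]octenone A5. It was turned down for three reasons. One oxygen atom would have to serve two carbinol carbons that are trans in the target, so the C10–O bond must be broken and oxygen brought back with inversion at a neopentyl carbon. The C9 carbonyl would have to be removed with allylic transposition to place C8=C9, at a cost of five or more extra steps. A ground-state cycloaddition onto the β,β-disubstituted enone carbon is also expected to lose against ylide dimerization, a limit the excited-state [2+2] does not share.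

Key step: step 4

## Route

Step 1
Reactants: 1 (S)-4-(tert-butyldimethylsilyloxy)cyclopent-2-en-1-one
Product: 2 tert-butyldimethyl{[(1S,2S)-2-methyl-4-(trimethylsilyloxy)cyclopent-3-en-1-yl]oxy}silane (methyl trans to the silyloxy group)
Conditions: Me2CuLi (from MeLi and CuI), TMSCl, Et3N, THF, −78 °C
Reagents that add atoms: lithium dimethylcuprate [Li+].C[Cu-]C; chlorotrimethylsilane C[Si](C)(C)Cl
Why: Conjugate addition of a Gilman cuprate with in situ O-silylation; methyl adds trans to the silyloxy group, trapping the regiodefined enolate prevents its equilibration and β-elimination, and the new methyl stereocenter is erased in step 2.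

Step 2
Reactants: 2 tert-butyldimethyl{[(1S,2S)-2-methyl-4-(trimethylsilyloxy)cyclopent-3-en-1-yl]oxy}silane
Product: 3 (S)-4-(tert-butyldimethylsilyloxy)-3-methylcyclopent-2-en-1-one
Conditions: Pd(OAc)2 (1 equiv), MeCN, rt
Reagents that add atoms: none
Why: Saegusa–Ito oxidation; the palladium enolate undergoes β-hydride elimination toward the methyl-bearing carbon (divalent palladium ends as zerovalent palladium), which restores the enone with methyl at the β-carbon and leaves the silyloxy stereocenter untouched.

Step 3
Reactants: 4 dimethyl 3-methylpentanedioate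
Product: 5 4-methyl-1,2-bis(trimethylsilyloxy)cyclopent-1-ene
Conditions: Na, TMSCl, toluene, reflux
Reagents that add atoms: chlorotrimethylsilane C[Si](C)(C)Cl
Why: Rühlmann variant of the acyloin condensation; the silyl chloride traps the enediolate and the methoxide, which makes five-membered ring closure clean; the product has a mirror plane, so its two olefinic carbons are equivalent.

Step 4
Reactants: 3 (S)-4-(tert-butyldimethylsilyloxy)-3-methylcyclopent-2-en-1-one; 5 4-methyl-1,2-bis(trimethylsilyloxy)cyclopent-1-ene
Product: 6 cis,anti,cis-tricyclic photoadduct (ring A with C4 ketone and upper-face C2–OTBS, C1–CH3 and H-5; cyclobutane C1–C5–C6–C10 on the lower face; C6 and C10 each carry OSiMe3 and are bridged by C7–C8(CH3)–C9)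
Conditions: hν (λ > 300 nm, Pyrex), 5 (4 equiv), hexane/CH2Cl2, −30 °C
Reagents that add atoms: none
Why: Enone–alkene [2+2] photocycloaddition of the de Mayo family; the closest known case is the addition of methylcyclopentenones to 1,2-bis(trimethylsilyloxy)cyclopentene followed by glycol cleavage to hydroazulenes. The enone triplet adds to the electron-rich alkene to give a 1,4-biradical, which closes the four-membered ring C1–C5–C6–C10 by radical recombination and so forms C1–C10, C5–C6 and the quaternary C1. A cyclopentenone can only give a cis-fused bicyclo[3.2.0]heptanone, so C1–CH3 and H-5 are locked cis. The alkene approaches the enone face anti to the C2 silyloxy group, which sits next to the β-carbon, so both new bonds lie on the lower face and the C1 methyl ends up cis to the C2 oxygen. No regiochemistry arises because the two olefinic carbons of 5 are equivalent. The configurations created at C6, C10 and C8 and the syn or anti arrangement of the outer rings are all erased later (C6 and C10 become carbonyls, C8 becomes sp2), so every such isomer converges on the same material. The step needs facial selectivity, secured by the silyloxy group, and cross-addition over enone dimerization, secured by the excess of 5.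

Step 5
Reactants: 6 cis,anti,cis-tricyclic photoadduct
Product: 7 tertiary alcohol of the photoadduct (C4: isopropyl on the upper face, OH on the lower face)
Conditions: i-PrMgCl, CeCl3 (anhydrous), THF, −78 °C
Reagents that add atoms: isopropylmagnesium chloride CC(C)[Mg]Cl
Why: Organocerium 1,2-addition (Imamoto conditions) suppresses enolization, β-elimination of the C2 silyloxy group and β-hydride reduction; attack is on the exo face of the bicyclo[3.2.0]heptanone, away from the cyclobutane and its C6 silyloxy group, and removing the C4 carbonyl now also prevents retro-aldol opening of the cyclobutane in step 6.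

Step 6
Reactants: 7 tertiary alcohol of the photoadduct
Product: 9 cis-fused 2-(tert-butyldimethylsilyloxy)-4-hydroxydaucane-6,10-dione (C8 epimers), via cyclobutanediol 8 (not isolated)
Conditions: K2CO3 (cat.), MeOH, 0 °C; then AcOH, Pb(OAc)4, 0 °C
Reagents that add atoms: none
Why: Methanolysis removes the two trimethylsilyl ethers but not the tert-butyldimethylsilyl ether, and Criegee glycol cleavage of the cis cyclobutane-1,2-diol breaks the C6–C10 bond that is not in the target; this releases ring B as a cycloheptane-1,4-dione with the cis ring fusion intact and forms no new stereocenter.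

Step 7
Reactants: 9 cis-fused 2-(tert-butyldimethylsilyloxy)-4-hydroxydaucane-6,10-dione
Product: 10 6-hydroxy-10-ketone (C6–OH on the upper face, anti to the C4 hydroxyl)
Conditions: Me4NBH(OAc)3, MeCN/AcOH, −30 °C
Reagents that add atoms: none
Why: Evans–Saksena reduction; the C4 hydroxyl exchanges onto boron and delivers hydride through a six-membered transition state to the lower face of the β-carbonyl C6, giving the anti-1,3-diol, while the C10 ketone has no β-hydroxyl and is not reduced by this mild reagent.

Step 8
Reactants: 10 6-hydroxy-10-ketone
Product: 11 6-O-tiglate 10-ketone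
Conditions: tigloyl chloride, Et3N, DMAP (cat.), CH2Cl2, 0 °C to rt
Reagents that add atoms: tigloyl chloride C/C=C(\C)C(=O)Cl
Why: Nucleophile-catalysed acylation of the only secondary alcohol; the tertiary C4 hydroxyl does not react and the E geometry of the enoate, the stable one, is retained.

Step 9
Reactants: 11 6-O-tiglate 10-ketone
Product: 12 8(9)-en-10-one (trisubstituted C8=C9 enone)
Conditions: IBX, DMSO/fluorobenzene, 65 °C
Reagents that add atoms: none
Why: IBX α,β-dehydrogenation of a ketone (Nicolaou conditions); C1 is quaternary, so enolization and unsaturation can only go toward C9, and loss of the C8 hydrogen funnels both C8 epimers into one enone.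

Step 10
Reactants: 12 8(9)-en-10-one
Product: 13 allylic alcohol (C10–OH on the lower face)
Conditions: NaBH4, CeCl3·7H2O, MeOH, −78 °C
Reagents that add atoms: none
Why: Luche 1,2-reduction; hydride should attack the convex upper face, anti to the ring A carbon C2 on the quaternary C1 (Felkin-type), which puts the C10 hydroxyl on the lower face, and the enoate ester is inert under these conditions.

Step 11
Reactants: 13 allylic alcohol
Product: 14 8,9-epoxy-10-ol (epoxide oxygen on the lower face, syn to C10–OH)
Conditions: VO(acac)2 (cat.), t-BuOOH, CH2Cl2, 0 °C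
Reagents that add atoms: tert-butyl hydroperoxide CC(C)(C)OO
Why: Sharpless vanadium-catalysed hydroxyl-directed epoxidation; the C10 vanadate delivers oxygen to the same face of the electron-rich trisubstituted C8=C9 bond, the syn selectivity known for cyclohept-2-enols, and the electron-poor tiglate double bond does not react.

Step 12
Reactants: 14 8,9-epoxy-10-ol
Product: 15 6,10-bis-O-tiglate 2-O-silyl ether
Conditions: tigloyl chloride, DMAP, Et3N, CH2Cl2, rt to 40 °C
Reagents that add atoms: tigloyl chloride C/C=C(\C)C(=O)Cl
Why: Acylation of the hindered neopentyl epoxy alcohol through the acylpyridinium ion; amine bases are too weak to start a Payne rearrangement and the tertiary alcohol stays free.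

Step 13
Reactants: 15 6,10-bis-O-tiglate 2-O-silyl ether
Product: 16 CNP0265715.1 (target)
Conditions: TBAF, AcOH, THF, 0 °C to rt
Reagents that add atoms: none
Why: Fluoride desilylation buffered with acetic acid keeps the medium near neutral, so the epoxide, both tiglates and the tertiary alcohol should survive and acyl migration to the freed C2 hydroxyl is held back; the C2 stereocenter comes unchanged from compound 1.

## Compound list

1 | (S)-4-(tert-butyldimethylsilyloxy)cyclopent-2-en-1-one | C1=CC(=O)C[C@@H]1O[Si](C)(C)C(C)(C)C | starting material
2 | tert-butyldimethyl{[(1S,2S)-2-methyl-4-(trimethylsilyloxy)cyclopent-3-en-1-yl]oxy}silane | C[Si](C)(C)OC1=C[C@H](C)[C@@H](O[Si](C)(C)C(C)(C)C)C1 | intermediate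
3 | (S)-4-(tert-butyldimethylsilyloxy)-3-methylcyclopent-2-en-1-one | CC1=CC(=O)C[C@@H]1O[Si](C)(C)C(C)(C)C | intermediate
4 | dimethyl 3-methylpentanedioate | COC(=O)CC(C)CC(=O)OC | starting material
5 | 4-methyl-1,2-bis(trimethylsilyloxy)cyclopent-1-ene | CC1CC(O[Si](C)(C)C)=C(O[Si](C)(C)C)C1 | intermediate
6 | cis,anti,cis-tricyclic photoadduct: C4 ketone, C2–OTBS, cyclobutane C1–C5–C6–C10 with OSiMe3 on C6 and C10, C7–C8(CH3)–C9 bridge | C[Si](C)(C)O[C@@]13CC(C)C[C@@]3(O[Si](C)(C)C)[C@@]2(C)[C@@H]1C(=O)C[C@@H]2O[Si](C)(C)C(C)(C)C | intermediate
7 | tertiary alcohol of the photoadduct: C4 bears OH (lower face) and isopropyl (upper face) | C[Si](C)(C)O[C@@]13CC(C)C[C@@]3(O[Si](C)(C)C)[C@@]2(C)[C@@H]1[C@](O)(C(C)C)C[C@@H]2O[Si](C)(C)C(C)(C)C | intermediate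
8 | cyclobutane-1,2-diol (C4, C6, C10 triol, C2–OTBS) | O[C@@]13CC(C)C[C@@]3(O)[C@@]2(C)[C@@H]1[C@](O)(C(C)C)C[C@@H]2O[Si](C)(C)C(C)(C)C | intermediate (not isolated)
9 | cis-fused 2-(tert-butyldimethylsilyloxy)-4-hydroxydaucane-6,10-dione (C8 epimers) | O=C1CC(C)CC(=O)[C@@]2(C)[C@@H]1[C@](O)(C(C)C)C[C@@H]2O[Si](C)(C)C(C)(C)C | intermediate
10 | 6-hydroxy-10-ketone: C6–OH upper face, C4–OH, C2–OTBS | O[C@H]1CC(C)CC(=O)[C@@]2(C)[C@@H]1[C@](O)(C(C)C)C[C@@H]2O[Si](C)(C)C(C)(C)C | intermediate
11 | 6-O-tiglate 10-ketone | C/C=C(\C)C(=O)O[C@H]1CC(C)CC(=O)[C@@]2(C)[C@@H]1[C@](O)(C(C)C)C[C@@H]2O[Si](C)(C)C(C)(C)C | intermediate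
12 | 6-O-tiglate 8(9)-en-10-one | C/C=C(\C)C(=O)O[C@H]1CC(C)=CC(=O)[C@@]2(C)[C@@H]1[C@](O)(C(C)C)C[C@@H]2O[Si](C)(C)C(C)(C)C | intermediate
13 | 6-O-tiglate 8(9)-en-10-ol (C10–OH lower face) | C/C=C(\C)C(=O)O[C@H]1CC(C)=C[C@H](O)[C@@]2(C)[C@@H]1[C@](O)(C(C)C)C[C@@H]2O[Si](C)(C)C(C)(C)C | intermediate
14 | 6-O-tiglate 8,9-epoxy-10-ol (epoxide lower face) | C/C=C(\C)C(=O)O[C@H]1C[C@]2(C)O[C@@H]2[C@H](O)[C@@]2(C)[C@@H]1[C@](O)(C(C)C)C[C@@H]2O[Si](C)(C)C(C)(C)C | intermediate
15 | 6,10-bis-O-tiglate 8,9-epoxide 2-O-tert-butyldimethylsilyl ether | C/C=C(\C)C(=O)O[C@H]1C[C@]2(C)O[C@@H]2[C@H](OC(=O)/C(C)=C/C)[C@@]2(C)[C@@H]1[C@](O)(C(C)C)C[C@@H]2O[Si](C)(C)C(C)(C)C | intermediate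
16 | CNP0265715.1, (1S,2S,4R,5S,6S,8S,9R,10R)-8,9-epoxy-2,4-dihydroxydaucane-6,10-diyl bis[(E)-2-methylbut-2-enoate] | C/C=C(\C)C(=O)O[C@H]1C[C@]2(C)O[C@@H]2[C@H](OC(=O)/C(C)=C/C)[C@@]2(C)[C@@H]1[C@](O)(C(C)C)C[C@@H]2O | target

## Step count and least certain steps

Total: 13 steps. Longest linear sequence: 12 steps (1, 2 and 4–13 from compound 1); step 3 is a one-step branch.

Step 4 (key step). Three contiguous fully substituted carbons are formed, so the cycloaddition may be slow enough for enone photodimerization and loss of the labile silyl ethers to take over, and facial discrimination by the C2 silyloxy group may be incomplete. The fallback sets out from 3 and returns at 9. Irradiation of 3 with the small partner vinylene carbonate should give the cis-fused cyclobutane carbonate F1. Organocerium addition as in step 5 then gives tertiary alcohol F2. Carbonate methanolysis (K2CO3, MeOH) and NaIO4 cleavage give the cis 1,4-dialdehyde F3. A (3+4) annulation with 3-iodo-2-[(trimethylsilyl)methyl]propene and SnF2 closes ring B as the exo-methylene diol F4. Hydrogenation (H2, Pd/C) gives the C8-methyl diol F5, and Dess–Martin oxidation of its two secondary alcohols gives 9.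

Step 5. The ketone may enolize toward C3 and eliminate the C2 silyloxy group, the branched reagent may reduce the carbonyl by β-hydride transfer, or addition may occur on the wrong face. The fallback sets out from 6 and returns at 7. The slimmer sp2 nucleophile isopropenylmagnesium bromide with CeCl3 gives the isopropenyl carbinol F6, and hydrogenation (H2, PtO2) of its only C=C bond gives 7.

Step 9. Enolization of the neopentyl ketone may be sluggish; at the temperature needed, over-oxidation to the cross-conjugated dienone or vinylogous elimination of the C6 tiglate may follow. The fallback sets out from 11 and returns at 12. Soft enolization (TMSOTf, Et3N) gives the silyl enol ether F7, in which the C4 hydroxyl is silylated as well. Saegusa–Ito oxidation with Pd(OAc)2 gives enone F8, and methanolysis of the tertiary trimethylsilyl ether (citric acid, MeOH) gives 12.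

Step 10. Facial selectivity of hydride delivery may be poor, or hydride may be delivered on the lower face through coordination to the C4 hydroxyl; either gives the C10 epimer. The fallback sets out from 12 and returns at 13. The epimeric alcohol F9 is inverted by a Mitsunobu reaction (4-nitrobenzoic acid, PPh3, DIAD) to the 4-nitrobenzoate F10. Its activated ester is cleaved selectively (K2CO3, MeOH, 0 °C) to 13.

## Further compounds

F1 | step 4 | cis-fused cyclobutane carbonate from 3 and vinylene carbonate (C4 ketone, C2–OTBS) | O=C1O[C@H]2[C@@H](O1)[C@@]3(C)[C@@H]2C(=O)C[C@@H]3O[Si](C)(C)C(C)(C)C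
F2 | step 4 | tertiary alcohol of F1 (C4: OH lower face, isopropyl upper face) | O=C1O[C@H]2[C@@H](O1)[C@@]3(C)[C@@H]2[C@](O)(C(C)C)C[C@@H]3O[Si](C)(C)C(C)(C)C
F3 | step 4 | cis 1,4-dialdehyde (C10 formyl on C1, C6 formyl on C5) | O=C[C@@]1(C)[C@@H](C=O)[C@](O)(C(C)C)C[C@@H]1O[Si](C)(C)C(C)(C)C
F4 | step 4 | ring B diol with exocyclic methylene at C8 (C6 and C10 carbinol epimers) | OC1CC(=C)CC(O)[C@@]2(C)[C@@H]1[C@](O)(C(C)C)C[C@@H]2O[Si](C)(C)C(C)(C)C
F5 | step 4 | ring B diol with C8 methyl (C6, C8 and C10 epimers) | OC1CC(C)CC(O)[C@@]2(C)[C@@H]1[C@](O)(C(C)C)C[C@@H]2O[Si](C)(C)C(C)(C)C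
F6 | step 5 | isopropenyl carbinol of the photoadduct | C[Si](C)(C)O[C@@]13CC(C)C[C@@]3(O[Si](C)(C)C)[C@@]2(C)[C@@H]1[C@](O)(C(C)=C)C[C@@H]2O[Si](C)(C)C(C)(C)C
F7 | step 9 | C10 trimethylsilyl enol ether of 11 with C4–OSiMe3 | C/C=C(\C)C(=O)O[C@H]1CC(C)C=C(O[Si](C)(C)C)[C@@]2(C)[C@@H]1[C@](O[Si](C)(C)C)(C(C)C)C[C@@H]2O[Si](C)(C)C(C)(C)C
F8 | step 9 | 8(9)-en-10-one with C4–OSiMe3 | C/C=C(\C)C(=O)O[C@H]1CC(C)=CC(=O)[C@@]2(C)[C@@H]1[C@](O[Si](C)(C)C)(C(C)C)C[C@@H]2O[Si](C)(C)C(C)(C)C
F9 | step 10 | C10 epimer of 13 (C10–OH upper face) | C/C=C(\C)C(=O)O[C@H]1CC(C)=C[C@@H](O)[C@@]2(C)[C@@H]1[C@](O)(C(C)C)C[C@@H]2O[Si](C)(C)C(C)(C)C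
F10 | step 10 | C10 4-nitrobenzoate with the C10 configuration of 13 | C/C=C(\C)C(=O)O[C@H]1CC(C)=C[C@H](OC(=O)c3ccc(cc3)[N+](=O)[O-])[C@@]2(C)[C@@H]1[C@](O)(C(C)C)C[C@@H]2O[Si](C)(C)C(C)(C)C
A1 | alternative 1 | metathesis diene: ring A with 1-(triethylsilyloxy)allyl on C1 and 1-(triethylsilyloxy)-3-methylbut-3-enyl on C5 | C=C(C)C[C@H](O[Si](CC)(CC)CC)[C@H]1[C@](O)(C(C)C)C[C@H](O[Si](C)(C)C(C)(C)C)[C@@]1(C)[C@@H](O[Si](CC)(CC)CC)C=C
A2 | alternative 2 | 2-diazo-5-(2-methoxy-4-methylphenyl)-6-methyl-5-(trimethylsilyloxy)heptan-3-one | CC(=[N+]=[N-])C(=O)C[C@@](O[Si](C)(C)C)(C(C)C)c1ccc(C)cc1OC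
A3 | alternative 2 | cycloheptatriene-fused cyclopentanone with isopropyl trans to the angular methyl | COC1=C2[C@](O[Si](C)(C)C)(C(C)C)CC(=O)[C@]2(C)C=CC(C)=C1
A4 | alternative 3 | 6-acetoxy-4-methyl-2H-pyran-3(6H)-one (racemic) | CC1=CC(OC(C)=O)OCC1=O
A5 | alternative 3 | oxygen-bridged (5+2) cycloadduct of 3 (C6–O–C10 bridge, C9 ketone, C7=C8) | C[C@@]12[C@@H](O[Si](C)(C)C(C)(C)C)CC(=O)[C@@H]1[C@@H]3C=C(C)C(=O)[C@H]2O3
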